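**Strategy.** The 14-membered carbocycle is opened at C9–C10. C10 is flanked by a phenylsulfonyl group and the C11=C12 alkene, so it is the acidic site of a geranyl-type sulfone. C9 is the CH2Br terminus of the 2-substituted allyl unit C9–C8(=C19), whose direct and allylically transposed substitutions give one constitution. One base-mediated operation therefore closes the ring without creating a permanent stereocentre. The precursor is an acyclic C10 sulfone/C9 allylic bromide that already carries C1, C2 and C7 (anti allylboration, asymmetric Baylis–Hillman reaction) and the C3=C4 alkene (alanate iodination, Negishi coupling). C2, C7 and C18 are protected as triethylsilyl, triisopropylsilyl and tert-butyldimethylsilyl ethers.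

Key step: step 17

Remark: cembrane numbering is used (C1 bears the isopropenyl group C15–C17; C18 = CH2O on C4; C19 = exocyclic CH2 on C8; C20 = CH3 on C12); 1, 5, 10, 11, β-isocupreidine and (R)-TRIP are taken as purchasable; aluminium alkoxides that are only protonated on work-up are not numbered.

**Route**

Step 1
Reactants: 1 geranyl bromide
Product: 2 geranyl phenyl sulfone
Conditions: PhSO2Na, DMF, rt
Reagents that add atoms: sodium benzenesulfinate, [Na+].[O-]S(=O)c1ccccc1
Why: SN2 S-alkylation of the sulfinate anion by the primary allylic bromide (sulfinate alkylation) should give the C10 sulfone with the E C11=C12 alkene unchanged.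

Step 2
Reactants: 2 geranyl phenyl sulfone
Product: 3 (2E,6E)-2,6-dimethyl-8-(phenylsulfonyl)octa-2,6-dien-1-ol (C16 alcohol)
Conditions: SeO2 (cat.), t-BuOOH, salicylic acid (cat.), CH2Cl2, rt
Reagents that add atoms: tert-butyl hydroperoxide, CC(C)(C)OO; selenium dioxide, O=[Se]=O
Why: Riley-type allylic oxidation (ene reaction, then [2,3]-sigmatropic shift) should select the E methyl group (C16) of the electron-richer terminal alkene, because the C11=C12 alkene is deactivated by the allylic sulfonyl group.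

Step 3
Reactants: 3 C16 alcohol
Product: 4 2-[(2E,6E)-2,6-dimethyl-8-(phenylsulfonyl)octa-2,6-dien-1-yl]-4,4,5,5-tetramethyl-1,3,2-dioxaborolane (C16 allylboronate)
Conditions: B2pin2, Pd(MeCN)4(BF4)2 (5 mol%), DMSO/MeOH, 40 °C
Reagents that add atoms: bis(pinacolato)diboron, CC1(C)OB(OC1(C)C)B1OC(C)(C)C(C)(C)O1
Why: Palladium-catalysed borylation of an allylic alcohol via an η3-allylpalladium intermediate should place boron on the unsubstituted terminus C16 and give the linear E allylboronate, the allylic sulfone being a much poorer leaving group than the activated hydroxyl.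

Step 4
Reactants: 5 but-2-yne-1,4-diol
Product: 6 4-[(tert-butyldimethylsilyl)oxy]but-2-yn-1-ol
Conditions: NaH (1 equiv), THF, 0 °C; then TBSCl, rt
Reagents that add atoms: tert-butyldimethylsilyl chloride, CC(C)(C)[Si](C)(C)Cl
Why: O-silylation of the sparingly soluble monosodium alkoxide of a symmetrical diol should stop at the mono-ether (monosilylation of a symmetrical diol); no stereochemistry is involved.

Step 5
Reactants: 6 4-[(tert-butyldimethylsilyl)oxy]but-2-yn-1-ol
Product: 8 (2Z)-4-[(tert-butyldimethylsilyl)oxy]-3-iodobut-2-en-1-ol, via cyclic sodium vinylalanate 7 (not isolated)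
Conditions: NaAlH2(OCH2CH2OCH3)2, THF, 0 °C; EtOAc; then I2, −78 °C
Reagents that add atoms: iodine, II
Why: Hydroxyl-directed trans-hydroalumination of the propargylic alcohol puts aluminium on the distal alkyne carbon (future C4) in a five-membered alanate, and iodinolysis with retention should give the Z iodide (iodine cis to CH2OH), which fixes the later cis relation of C2 and C5.

Step 6
Reactants: 8 (2Z)-iodo allylic alcohol
Product: 9 (2Z)-4-[(tert-butyldimethylsilyl)oxy]-3-iodobut-2-enal
Conditions: MnO2, CH2Cl2, rt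
Reagents that add atoms: none
Why: Neutral heterogeneous oxidation of an allylic alcohol by MnO2 should give the β-iodo enal without Z/E isomerisation.

Step 7
Reactants: 10 3-[(tert-butyldimethylsilyl)oxy]propanal; 11 1,1,1,3,3,3-hexafluoropropan-2-yl acrylate
Product: 12 1,1,1,3,3,3-hexafluoropropan-2-yl (3R)-5-[(tert-butyldimethylsilyl)oxy]-3-hydroxy-2-methylidenepentanoate
Conditions: β-isocupreidine (C19H22N2O2, 10 mol%), DMF, −55 °C
Reagents that add atoms: none
Why: Asymmetric Morita–Baylis–Hillman reaction of the activated fluoroalkyl acrylate, in which the quinuclidine nitrogen adds to the acrylate and the phenolic OH of the catalyst hydrogen-bonds to the aldol betaine, should set C7 as R.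

Step 8
Reactants: 12 hexafluoroisopropyl ester
Product: 13 methyl (3R)-5-[(tert-butyldimethylsilyl)oxy]-3-hydroxy-2-methylidenepentanoate
Conditions: NaOMe (cat.), MeOH, 0 °C
Reagents that add atoms: methanol, CO
Why: Transesterification of the activated ester to the methyl ester should remove the acylating group before the C5 hydroxyl is freed, so that lactonisation is not invited.

Step 9
Reactants: 13 methyl ester
Product: 14 methyl (3R)-5-[(tert-butyldimethylsilyl)oxy]-2-methylidene-3-[(triisopropylsilyl)oxy]pentanoate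
Conditions: TIPSOTf, 2,6-lutidine, CH2Cl2, 0 °C
Reagents that add atoms: triisopropylsilyl trifluoromethanesulfonate, CC(C)[Si](C(C)C)(C(C)C)OS(=O)(=O)C(F)(F)F
Why: Silylation of the secondary alcohol with a silyl triflate and a non-nucleophilic base avoids conjugate addition to the acrylate, and the bulky C7 ether is chosen to outlast two later selective desilylations.

Step 10
Reactants: 14 bis-silyl ether
Product: 15 methyl (3R)-5-hydroxy-2-methylidene-3-[(triisopropylsilyl)oxy]pentanoate
Conditions: HF·pyridine, pyridine, THF, 0 °C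
Reagents that add atoms: none
Why: Buffered fluoride cleaves the primary tert-butyldimethylsilyl ether much faster than the hindered secondary triisopropylsilyl ether (selective desilylation); the alcohol is taken on at once.

Step 11
Reactants: 15 primary alcohol
Product: 16 methyl (3R)-5-iodo-2-methylidene-3-[(triisopropylsilyl)oxy]pentanoate
Conditions: I2, PPh3, imidazole, CH2Cl2, 0 °C
Reagents that add atoms: iodine, II
Why: Appel-type iodination through an alkoxyphosphonium ion converts the primary alcohol into the C5 iodide without touching C7.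

Step 12
Reactants: 4 C16 allylboronate; 9 (2Z)-β-iodo enal
Product: 18 (2Z,4R,5R,8E)-1-[(tert-butyldimethylsilyl)oxy]-2-iodo-8-methyl-10-(phenylsulfonyl)-5-(prop-1-en-2-yl)deca-2,8-dien-4-ol (cembrane C1 R; C2 R), via pinacol borate ester 17 (not isolated)
Conditions: (R)-3,3′-bis(2,4,6-triisopropylphenyl)-1,1′-binaphthyl-2,2′-diyl hydrogen phosphate [(R)-TRIP, C50H57O4P, 5 mol%], 4 Å MS, toluene, −30 °C; aqueous work-up
Reagents that add atoms: none
Why: Chiral phosphoric acid-catalysed allylboration through a chair transition state should give the anti C1/C2 pair from the E γ-substituent, while the (R)-acid, bound to the boronate oxygen, directs attack to the Re face of the enal (C2 is labelled R here only because iodine raises the priority of C3).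

Step 13
Reactants: 18 iodo alcohol
Product: 19 C2 triethylsilyl ether of 18 (cembrane C1 R; C2 R; 3Z; 11E)
Conditions: TESOTf, 2,6-lutidine, CH2Cl2, −78 °C
Reagents that add atoms: triethylsilyl trifluoromethanesulfonate, CC[Si](CC)(CC)OS(=O)(=O)C(F)(F)F
Why: Triflate-mediated silylation protects the hindered secondary allylic alcohol so that it cannot quench the organozinc reagent or the later carbanion.

Step 14
Reactants: 16 C5 iodide; 19 alkenyl iodide
Product: 21 methyl (3R,6E,8S,9R,12E)-6-{[(tert-butyldimethylsilyl)oxy]methyl}-12-methyl-2-methylidene-14-(phenylsulfonyl)-9-(prop-1-en-2-yl)-8-[(triethylsilyl)oxy]-3-[(triisopropylsilyl)oxy]tetradeca-6,12-dienoate (seco C9 ester), via alkylzinc iodide 20 (not isolated)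
Conditions: 16, Zn dust, LiCl, THF, 30 °C; then 19, PdCl2(dppf) (5 mol%), THF, rt
Reagents that add atoms: none
Why: Negishi sp3–sp2 coupling, in which the ester-tolerant alkylzinc iodide (silyloxy group γ to zinc, so no β-elimination) transmetallates to the alkenylpalladium formed by oxidative addition of zerovalent palladium to the C–I bond, should form C4–C5 with retention of alkene geometry (C5 cis to C2, 3E by the sequence rule) and leave the allylic sulfone alone at room temperature.

Step 15
Reactants: 21 seco C9 ester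
Product: 22 (1R,2S,3E,7R,11E)-18-[(tert-butyldimethylsilyl)oxy]-10-(phenylsulfonyl)-2-[(triethylsilyl)oxy]-7-[(triisopropylsilyl)oxy]-9,10-secocembra-3,8(19),11,15-tetraen-9-ol (C9 allylic alcohol)
Conditions: i-Bu2AlH, CH2Cl2, −78 °C
Reagents that add atoms: none
Why: 1,2-Reduction of the α,β-unsaturated ester by the aluminium hydride gives the allylic alcohol, the sulfone and silyl ethers being inert at low temperature.

Step 16
Reactants: 22 C9 allylic alcohol
Product: 24 (1R,2S,3E,7R,11E)-9-bromo-18-[(tert-butyldimethylsilyl)oxy]-10-(phenylsulfonyl)-2-[(triethylsilyl)oxy]-7-[(triisopropylsilyl)oxy]-9,10-secocembra-3,8(19),11,15-tetraene (seco precursor), via C9 mesylate 23 (not isolated)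
Conditions: MsCl, Et3N, THF, −40 °C; then LiBr, 0 °C
Reagents that add atoms: lithium bromide, [Li+].[Br-]
Why: Mesylation followed by SN2 displacement with bromide (Finkelstein-type exchange) makes the allylic bromide under non-acidic conditions that spare the triethylsilyl ether.

Step 17
Reactants: 24 seco precursor
Product: 26 (1R,2S,3E,7R,11E)-18-[(tert-butyldimethylsilyl)oxy]-10-(phenylsulfonyl)-2-[(triethylsilyl)oxy]-7-[(triisopropylsilyl)oxy]cembra-3,8(19),11,15-tetraene (both C10 epimers), via potassium C10 carbanion 25 (not isolated)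
Conditions: KN(SiMe3)2 (1.3 equiv), THF, 0.002 M, syringe-pump addition of 24, −78 → 0 °C
Reagents that add atoms: none
Why: KN(SiMe3)2 removes the C10 proton, which is acidified by the phenylsulfonyl group and allylic to C11=C12, and the sulfonyl-stabilised allyl anion attacks through its α-carbon and displaces bromide from C9. The closest known reaction type is the intramolecular alkylation of allylic sulfone carbanions by allylic halides, which has been used to close 14-membered terpenoid carbocycles. The 14-membered ring closes in exo-tet fashion at C9; attack at C19 with allylic transposition would give the same constitution, because C9 and C19 are the equivalent CH2 termini of the 2-substituted allyl unit. No stereocentre of the target is created: C10 becomes a temporary stereocentre whose two epimers converge in step 18, and C1, C2 and C7 are spectators. The step needs ring closure to outrun intermolecular alkylation, which high dilution and slow addition should secure, and α- rather than γ-alkylation, which the charge next to sulfur and the strain of the alternative 12-membered ring secure; the E C11=C12 geometry is kept because that bond is not involved.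

Step 18
Reactants: 26 macrocyclic C10 sulfone
Product: 27 (1R,2S,3E,7R,11E)-18-[(tert-butyldimethylsilyl)oxy]-2-[(triethylsilyl)oxy]-7-[(triisopropylsilyl)oxy]cembra-3,8(19),11,15-tetraene
Conditions: PdCl2(dppp) (10 mol%), LiBHEt3, THF, 0 °C → rt
Reagents that add atoms: none
Why: Palladium-catalysed reductive desulfonylation, in which zerovalent palladium ionises the allylic sulfone to a C10–C12 η3-allyl complex and hydride is delivered to the less substituted terminus C10, should give the CH2 group and keep the trisubstituted E C11=C12 alkene; the allylic silyl ethers are not leaving groups.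

Step 19
Reactants: 27 tris-silyl ether
Product: 28 (1R,2S,3E,7R,11E)-7-[(triisopropylsilyl)oxy]cembra-3,8(19),11,15-tetraene-2,18-diol
Conditions: HF·pyridine, pyridine, THF, 0 °C → rt
Reagents that add atoms: none
Why: Buffered fluoride cleaves the secondary triethylsilyl and primary tert-butyldimethylsilyl ethers, while the hindered secondary triisopropylsilyl ether at C7 should survive (selective desilylation).

Step 20
Reactants: 28 diol
Product: 29 (1R,2S,3E,7R,11E)-7-[(triisopropylsilyl)oxy]cembra-3,8(19),11,15-tetraene-2,18-diyl diacetate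
Conditions: Ac2O, pyridine, 4-(dimethylamino)pyridine (cat.), CH2Cl2, rt
Reagents that add atoms: acetic anhydride, CC(=O)OC(C)=O
Why: Nucleophile-catalysed acylation acetylates both free hydroxyls while C7 stays masked.

Step 21
Reactants: 29 diacetate
Product: 30 (1R,2S,3E,7R,11E)-7-hydroxycembra-3,8(19),11,15-tetraene-2,18-diyl diacetate (CNP0077636.1)
Conditions: HF·pyridine, THF, rt
Reagents that add atoms: none
Why: Unbuffered fluoride under mildly acidic conditions removes the triisopropylsilyl ether without cleaving or migrating the allylic acetates (silyl ether cleavage).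

**Compound list**

1 | geranyl bromide, (2E)-1-bromo-3,7-dimethylocta-2,6-diene | BrC/C=C(\C)CCC=C(C)C | starting material
2 | geranyl phenyl sulfone | O=S(=O)(c1ccccc1)C/C=C(\C)CCC=C(C)C | intermediate
3 | (2E,6E)-2,6-dimethyl-8-(phenylsulfonyl)octa-2,6-dien-1-ol | O=S(=O)(c1ccccc1)C/C=C(\C)CC/C=C(\C)CO | intermediate
4 | 2-[(2E,6E)-2,6-dimethyl-8-(phenylsulfonyl)octa-2,6-dien-1-yl]-4,4,5,5-tetramethyl-1,3,2-dioxaborolane | O=S(=O)(c1ccccc1)C/C=C(\C)CC/C=C(\C)CB1OC(C)(C)C(C)(C)O1 | intermediate
5 | but-2-yne-1,4-diol | OCC#CCO | starting material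
6 | 4-[(tert-butyldimethylsilyl)oxy]but-2-yn-1-ol | OCC#CCO[Si](C)(C)C(C)(C)C | intermediate
7 | cyclic sodium vinylalanate from 6 (five-membered O–Al–C=C ring; not isolated) | [Na+].COCCO[Al-]1(OCCOC)OCC=C1CO[Si](C)(C)C(C)(C)C | intermediate
8 | (2Z)-4-[(tert-butyldimethylsilyl)oxy]-3-iodobut-2-en-1-ol | OC/C=C(\I)CO[Si](C)(C)C(C)(C)C | intermediate
9 | (2Z)-4-[(tert-butyldimethylsilyl)oxy]-3-iodobut-2-enal | O=C/C=C(\I)CO[Si](C)(C)C(C)(C)C | intermediate
10 | 3-[(tert-butyldimethylsilyl)oxy]propanal | O=CCCO[Si](C)(C)C(C)(C)C | starting material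
11 | 1,1,1,3,3,3-hexafluoropropan-2-yl acrylate | C=CC(=O)OC(C(F)(F)F)C(F)(F)F | starting material
12 | 1,1,1,3,3,3-hexafluoropropan-2-yl (3R)-5-[(tert-butyldimethylsilyl)oxy]-3-hydroxy-2-methylidenepentanoate | C=C(C(=O)OC(C(F)(F)F)C(F)(F)F)[C@H](O)CCO[Si](C)(C)C(C)(C)C | intermediate
13 | methyl (3R)-5-[(tert-butyldimethylsilyl)oxy]-3-hydroxy-2-methylidenepentanoate | C=C(C(=O)OC)[C@H](O)CCO[Si](C)(C)C(C)(C)C | intermediate
14 | methyl (3R)-5-[(tert-butyldimethylsilyl)oxy]-2-methylidene-3-[(triisopropylsilyl)oxy]pentanoate | C=C(C(=O)OC)[C@H](O[Si](C(C)C)(C(C)C)C(C)C)CCO[Si](C)(C)C(C)(C)C | intermediate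
15 | methyl (3R)-5-hydroxy-2-methylidene-3-[(triisopropylsilyl)oxy]pentanoate | C=C(C(=O)OC)[C@H](O[Si](C(C)C)(C(C)C)C(C)C)CCO | intermediate
16 | methyl (3R)-5-iodo-2-methylidene-3-[(triisopropylsilyl)oxy]pentanoate | C=C(C(=O)OC)[C@H](O[Si](C(C)C)(C(C)C)C(C)C)CCI | intermediate
17 | pinacol borate ester of 18 (O–B at C2; not isolated) | O=S(=O)(c1ccccc1)C/C=C(\C)CC[C@H](C(=C)C)[C@@H](OB1OC(C)(C)C(C)(C)O1)/C=C(\I)CO[Si](C)(C)C(C)(C)C | intermediate
18 | (2Z,4R,5R,8E)-1-[(tert-butyldimethylsilyl)oxy]-2-iodo-8-methyl-10-(phenylsulfonyl)-5-(prop-1-en-2-yl)deca-2,8-dien-4-ol | O=S(=O)(c1ccccc1)C/C=C(\C)CC[C@H](C(=C)C)[C@@H](O)/C=C(\I)CO[Si](C)(C)C(C)(C)C | intermediate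
19 | C2 triethylsilyl ether of 18 | O=S(=O)(c1ccccc1)C/C=C(\C)CC[C@H](C(=C)C)[C@@H](O[Si](CC)(CC)CC)/C=C(\I)CO[Si](C)(C)C(C)(C)C | intermediate
20 | [(3R)-4-(methoxycarbonyl)-3-[(triisopropylsilyl)oxy]pent-4-en-1-yl]zinc iodide (not isolated) | C=C(C(=O)OC)[C@H](O[Si](C(C)C)(C(C)C)C(C)C)CC[Zn]I | intermediate
21 | methyl (3R,6E,8S,9R,12E)-6-{[(tert-butyldimethylsilyl)oxy]methyl}-12-methyl-2-methylidene-14-(phenylsulfonyl)-9-(prop-1-en-2-yl)-8-[(triethylsilyl)oxy]-3-[(triisopropylsilyl)oxy]tetradeca-6,12-dienoate | O=S(=O)(c1ccccc1)C/C=C(\C)CC[C@H](C(=C)C)[C@@H](O[Si](CC)(CC)CC)/C=C(/CO[Si](C)(C)C(C)(C)C)CC[C@@H](O[Si](C(C)C)(C(C)C)C(C)C)C(=C)C(=O)OC | intermediate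
22 | (1R,2S,3E,7R,11E)-18-[(tert-butyldimethylsilyl)oxy]-10-(phenylsulfonyl)-2-[(triethylsilyl)oxy]-7-[(triisopropylsilyl)oxy]-9,10-secocembra-3,8(19),11,15-tetraen-9-ol | O=S(=O)(c1ccccc1)C/C=C(\C)CC[C@H](C(=C)C)[C@@H](O[Si](CC)(CC)CC)/C=C(/CO[Si](C)(C)C(C)(C)C)CC[C@@H](O[Si](C(C)C)(C(C)C)C(C)C)C(=C)CO | intermediate
23 | C9 methanesulfonate of 22 (not isolated) | O=S(=O)(c1ccccc1)C/C=C(\C)CC[C@H](C(=C)C)[C@@H](O[Si](CC)(CC)CC)/C=C(/CO[Si](C)(C)C(C)(C)C)CC[C@@H](O[Si](C(C)C)(C(C)C)C(C)C)C(=C)COS(C)(=O)=O | intermediate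
24 | (1R,2S,3E,7R,11E)-9-bromo-18-[(tert-butyldimethylsilyl)oxy]-10-(phenylsulfonyl)-2-[(triethylsilyl)oxy]-7-[(triisopropylsilyl)oxy]-9,10-secocembra-3,8(19),11,15-tetraene (seco precursor) | O=S(=O)(c1ccccc1)C/C=C(\C)CC[C@H](C(=C)C)[C@@H](O[Si](CC)(CC)CC)/C=C(/CO[Si](C)(C)C(C)(C)C)CC[C@@H](O[Si](C(C)C)(C(C)C)C(C)C)C(=C)CBr | intermediate
25 | potassium C10 carbanion of 24 (not isolated) | [K+].O=S(=O)(c1ccccc1)[CH-]/C=C(\C)CC[C@H](C(=C)C)[C@@H](O[Si](CC)(CC)CC)/C=C(/CO[Si](C)(C)C(C)(C)C)CC[C@@H](O[Si](C(C)C)(C(C)C)C(C)C)C(=C)CBr | intermediate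
26 | (1R,2S,3E,7R,11E)-18-[(tert-butyldimethylsilyl)oxy]-10-(phenylsulfonyl)-2-[(triethylsilyl)oxy]-7-[(triisopropylsilyl)oxy]cembra-3,8(19),11,15-tetraene, both C10 epimers | C=C1CC(S(=O)(=O)c2ccccc2)/C=C(\C)CC[C@H](C(=C)C)[C@@H](O[Si](CC)(CC)CC)/C=C(/CO[Si](C)(C)C(C)(C)C)CC[C@H]1O[Si](C(C)C)(C(C)C)C(C)C | intermediate
27 | (1R,2S,3E,7R,11E)-18-[(tert-butyldimethylsilyl)oxy]-2-[(triethylsilyl)oxy]-7-[(triisopropylsilyl)oxy]cembra-3,8(19),11,15-tetraene | C=C1CC/C=C(\C)CC[C@H](C(=C)C)[C@@H](O[Si](CC)(CC)CC)/C=C(/CO[Si](C)(C)C(C)(C)C)CC[C@H]1O[Si](C(C)C)(C(C)C)C(C)C | intermediate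
28 | (1R,2S,3E,7R,11E)-7-[(triisopropylsilyl)oxy]cembra-3,8(19),11,15-tetraene-2,18-diol | C=C1CC/C=C(\C)CC[C@H](C(=C)C)[C@@H](O)/C=C(/CO)CC[C@H]1O[Si](C(C)C)(C(C)C)C(C)C | intermediate
29 | (1R,2S,3E,7R,11E)-7-[(triisopropylsilyl)oxy]cembra-3,8(19),11,15-tetraene-2,18-diyl diacetate | C=C1CC/C=C(\C)CC[C@H](C(=C)C)[C@@H](OC(C)=O)/C=C(/COC(C)=O)CC[C@H]1O[Si](C(C)C)(C(C)C)C(C)C | intermediate
30 | (1R,2S,3E,7R,11E)-7-hydroxycembra-3,8(19),11,15-tetraene-2,18-diyl diacetate (CNP0077636.1) | C=C1CC/C=C(\C)CC[C@H](C(=C)C)[C@@H](OC(C)=O)/C=C(/COC(C)=O)CC[C@H]1O | target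

**Step count and risk**

Total step count: 21. Longest linear sequence: 13 steps (steps 7–11 and 14–21 from 10; equally steps 1–3 and 12–21 from 1).

Steps most likely to fail:

1. Step 17 (macrocyclisation). Intermolecular alkylation may outrun ring closure and give oligomers, or the base may consume the allylic bromide before the carbanion reacts. The fallback forms C9–C10 between two molecules and closes the ring at C4–C5 instead; it sets out from 16 and 19 and comes back at 26. Ester 16 would be reduced (i-Bu2AlH, CH2Cl2, −78 °C) to (3R)-5-iodo-2-methylidene-3-[(triisopropylsilyl)oxy]pentan-1-ol F1. Appel bromination (CBr4, PPh3) would give {[(3R)-4-(bromomethyl)-1-iodopent-4-en-3-yl]oxy}triisopropylsilane F2. The lithium carbanion of 19 (LiN(SiMe3)2, THF, −78 °C) would be alkylated at the allylic bromide of F2 to give the 4,5-seco C10 sulfone diiodide F3 (C4 alkenyl iodide, C5 primary iodide, both C10 epimers). Zinc insertion into the primary C–I bond (Zn dust, LiCl, THF) would give the alkylzinc iodide F4, and intramolecular Negishi coupling (PdCl2(dppf), THF, high dilution) with the C4 alkenyl iodide would give 26.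

2. Step 12 (allylboration). Addition of the hindered trisubstituted allylboronate may be slow, and facial selectivity on the β-iodo enal may be insufficient. The fallback replaces boron by chromium; it sets out from 3 (with 9) and comes back at 18. Alcohol 3 would be converted (MsCl, Et3N; LiBr) into (2E,6E)-8-bromo-3,7-dimethyl-1-(phenylsulfonyl)octa-2,6-diene F5. A catalytic asymmetric Nozaki–Hiyama allylation of 9 (CrCl2 cat., Mn, Me3SiCl, Et3N, chiral 1,8-bis(oxazolinyl)carbazole ligand, THF) would give the C2 trimethylsilyl ether of 18 F6, which would be cleaved by citric acid in MeOH to 18. The chair transition state of the γ-substituted allylchromium should give the anti pair, the ligand enantiomer being chosen for Re-face addition, and the alkenyl iodide is inert to CrCl2 without a nickel co-catalyst.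

3. Step 7 (asymmetric Baylis–Hillman reaction). Conversion of the β-silyloxy aldehyde may be low, and diversion to a dioxanone by-product may erode enantiomeric purity. The fallback sets C7 by hydrogenation; it sets out from 10 and comes back at 13. Roskamp homologation of 10 (methyl diazoacetate, SnCl2, CH2Cl2) would give methyl 5-[(tert-butyldimethylsilyl)oxy]-3-oxopentanoate F7. Noyori hydrogenation (RuCl2[(R)-BINAP], H2, MeOH) would give methyl (3R)-5-[(tert-butyldimethylsilyl)oxy]-3-hydroxypentanoate F8. Fráter–Seebach dianion formation (LiN(i-Pr)2, 2 equiv) and trapping with Eschenmoser's salt would give the α-(dimethylaminomethyl) ester F9. Quaternisation with MeI would give the ammonium iodide F10, and elimination with DBU would give 13.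

**Further compounds**

F1 | step 17 | (3R)-5-iodo-2-methylidene-3-[(triisopropylsilyl)oxy]pentan-1-ol | C=C(CO)[C@H](O[Si](C(C)C)(C(C)C)C(C)C)CCI
F2 | step 17 | {[(3R)-4-(bromomethyl)-1-iodopent-4-en-3-yl]oxy}triisopropylsilane | C=C(CBr)[C@H](O[Si](C(C)C)(C(C)C)C(C)C)CCI
F3 | step 17 | 4,5-seco C10 sulfone diiodide (C9–C10 joined; both C10 epimers) | ICC[C@@H](O[Si](C(C)C)(C(C)C)C(C)C)C(=C)CC(S(=O)(=O)c1ccccc1)/C=C(\C)CC[C@H](C(=C)C)[C@@H](O[Si](CC)(CC)CC)/C=C(\I)CO[Si](C)(C)C(C)(C)C
F4 | step 17 | C5 alkylzinc iodide from F3 | I[Zn]CC[C@@H](O[Si](C(C)C)(C(C)C)C(C)C)C(=C)CC(S(=O)(=O)c1ccccc1)/C=C(\C)CC[C@H](C(=C)C)[C@@H](O[Si](CC)(CC)CC)/C=C(\I)CO[Si](C)(C)C(C)(C)C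
F5 | step 12 | (2E,6E)-8-bromo-3,7-dimethyl-1-(phenylsulfonyl)octa-2,6-diene | O=S(=O)(c1ccccc1)C/C=C(\C)CC/C=C(\C)CBr
F6 | step 12 | C2 trimethylsilyl ether of 18 | O=S(=O)(c1ccccc1)C/C=C(\C)CC[C@H](C(=C)C)[C@@H](O[Si](C)(C)C)/C=C(\I)CO[Si](C)(C)C(C)(C)C
F7 | step 7 | methyl 5-[(tert-butyldimethylsilyl)oxy]-3-oxopentanoate | COC(=O)CC(=O)CCO[Si](C)(C)C(C)(C)C
F8 | step 7 | methyl (3R)-5-[(tert-butyldimethylsilyl)oxy]-3-hydroxypentanoate | COC(=O)C[C@H](O)CCO[Si](C)(C)C(C)(C)C
F9 | step 7 | methyl (3R)-5-[(tert-butyldimethylsilyl)oxy]-2-[(dimethylamino)methyl]-3-hydroxypentanoate (C2 epimers) | COC(=O)C(CN(C)C)[C@H](O)CCO[Si](C)(C)C(C)(C)C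
F10 | step 7 | trimethylammonium iodide from F9 | COC(=O)C(C[N+](C)(C)C)[C@H](O)CCO[Si](C)(C)C(C)(C)C.[I-]
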